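**Plan**
- Retrosynthesis first cuts the CH2–CH bond of each prenyl group (at C8 of ring A and at C3' of ring B). Each of these CH2 carbons is ortho to a phenol oxygen (O7 and O4'), so each can be the exocyclic terminus of an ortho-quinone methide released from an O-Boc salicyl alcohol.
- Next come the two aryl–CH2OH bonds (C8–C and C3'–C, twofold ortho-formylation then reduction), then ring C at O1–C2 together with the C3–OH bond (Algar–Flynn–Oyamada), then the Cα–Cβ bond of a chalcone (Claisen–Schmidt).
- Forward: rings A and B are bought in (phloroacetophenone, 4-(benzyloxy)benzaldehyde) and joined as a chalcone; ring C closes in step 4; both one-carbon units are added in step 7; both prenyl chains are completed in step 10; MOM removal ends the route.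
- Protecting groups: benzyl on O7 and O4' (removed by hydrogenolysis before any alkene is present), MOM on O3 and O5 (removed last), Boc on O7 and O4' as the trigger.
- Stereochemistry: the target has no stereocentre; the trisubstituted alkenes arrive intact with the isobutenyl reagent, and the E-alkene of the chalcone is consumed in ring closure.

Key step: step 10

Assumption: 2-methylprop-1-enylmagnesium bromide is bought as its THF solution and titrated before use.

**Step 1**
Reactants: 1 2,4,6-trihydroxyacetophenone
Product: 2 1-[4-(benzyloxy)-2,6-dihydroxyphenyl]ethanone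
Conditions: BnBr (1.0 equiv), K2CO3 (1.1 equiv), DMF, 0 °C → rt
Reagents that add atoms: benzyl bromide, BrCc1ccccc1
Why: Williamson ether synthesis with one equivalent of halide should alkylate the 4-hydroxyl, the most acidic one and the only one not held in a hydrogen bond to the acetyl carbonyl, leaving the two equivalent ortho hydroxyls free.

**Step 2**
Reactants: 2 1-[4-(benzyloxy)-2,6-dihydroxyphenyl]ethanone
Product: 3 1-[4-(benzyloxy)-2-hydroxy-6-(methoxymethoxy)phenyl]ethanone
Conditions: MOMCl (1.1 equiv), iPr2NEt (1.5 equiv), CH2Cl2, 0 °C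
Reagents that add atoms: chloromethyl methyl ether, COCCl
Why: O-alkylation with MOMCl under amine base (acetal ether formation) should cap one of the two equivalent ortho hydroxyls, after which the remaining one is held in the chelate with the ketone and resists a second alkylation under these mild conditions.

**Step 3**
Reactants: 3 1-[4-(benzyloxy)-2-hydroxy-6-(methoxymethoxy)phenyl]ethanone; 4 4-(benzyloxy)benzaldehyde
Product: 5 (E)-1-[4-(benzyloxy)-2-hydroxy-6-(methoxymethoxy)phenyl]-3-[4-(benzyloxy)phenyl]prop-2-en-1-one
Conditions: KOH (50% aq.), EtOH/THF, rt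
Reagents that add atoms: none
Why: Claisen–Schmidt condensation, in which the ketone enolate adds to the non-enolizable aldehyde and E1cB loss of water gives the E-enone, the free 2-hydroxyl being present as its phenoxide and the ethers being inert to hydroxide.

**Step 4**
Reactants: 5 (E)-1-[4-(benzyloxy)-2-hydroxy-6-(methoxymethoxy)phenyl]-3-[4-(benzyloxy)phenyl]prop-2-en-1-one
Product: 6 7-(benzyloxy)-2-[4-(benzyloxy)phenyl]-3-hydroxy-5-(methoxymethoxy)-4H-chromen-4-one
Conditions: H2O2 (30% aq.), NaOH (2 M aq.), MeOH/THF, 0 °C → rt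
Reagents that add atoms: hydrogen peroxide, OO
Why: Algar–Flynn–Oyamada reaction, in which alkaline hydrogen peroxide epoxidizes the enone, the phenoxide opens the epoxide at the benzylic carbon to close ring C in a 6-endo mode and further oxidation of the dihydroflavonol gives the flavonol, the 4-alkoxy group on ring B favouring benzylic attack over aurone formation.

**Step 5**
Reactants: 6 7-(benzyloxy)-2-[4-(benzyloxy)phenyl]-3-hydroxy-5-(methoxymethoxy)-4H-chromen-4-one
Product: 7 7-(benzyloxy)-2-[4-(benzyloxy)phenyl]-3,5-bis(methoxymethoxy)-4H-chromen-4-one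
Conditions: MOMCl (2 equiv), iPr2NEt (3 equiv), CH2Cl2, 0 °C → rt
Reagents that add atoms: chloromethyl methyl ether, COCCl
Why: Acetal ether formation (MOM protection) of the acidic enolic 3-hydroxyl, the only free hydroxyl in 6, is standard for flavonols.

**Step 6**
Reactants: 7 7-(benzyloxy)-2-[4-(benzyloxy)phenyl]-3,5-bis(methoxymethoxy)-4H-chromen-4-one
Product: 8 3,5-bis-O-MOM-kaempferol [7-hydroxy-2-(4-hydroxyphenyl)-3,5-bis(methoxymethoxy)-4H-chromen-4-one]
Conditions: H2 (1 atm), 10% Pd/C, EtOAc/MeOH, rt
Reagents that add atoms: none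
Why: Catalytic hydrogenolysis cleaves the two benzyl aryl ethers while the MOM acetals and the tetrasubstituted vinylogous-ester C2=C3 bond of the chromone are left alone, which frees exactly the 7- and 4'-phenols.

**Step 7**
Reactants: 8 3,5-bis-O-MOM-kaempferol
Product: 9 8,3'-diformyl-3,5-bis-O-MOM-kaempferol [2-(3-formyl-4-hydroxyphenyl)-7-hydroxy-3,5-bis(methoxymethoxy)-4-oxo-4H-chromene-8-carbaldehyde]
Conditions: MgCl2 (anhydrous, 4 equiv), Et3N (8 equiv), paraformaldehyde (14 equiv), MeCN, reflux; cold 1 M HCl work-up
Reagents that add atoms: paraformaldehyde (as formaldehyde), C=O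
Why: Magnesium-mediated ortho-formylation of phenols (Casnati–Skattebøl reaction), in which each magnesium phenoxide delivers formaldehyde to an ortho carbon and a second formaldehyde oxidizes the benzylic alkoxide by hydride transfer; on ring B the two ortho sites are equivalent, and on ring A C8 is expected over C6 because it ends the C7–C8 bond of higher double-bond character in 7-hydroxychromones and is flanked only by the ring oxygen, whereas C6 is crowded by the 5-OMOM group.

**Step 8**
Reactants: 9 8,3'-diformyl-3,5-bis-O-MOM-kaempferol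
Product: 10 7,4'-bis-O-Boc-8,3'-diformyl-3,5-bis-O-MOM-kaempferol
Conditions: Boc2O (2.5 equiv), DMAP (0.1 equiv), iPr2NEt (2.5 equiv), CH2Cl2, 0 °C → rt
Reagents that add atoms: di-tert-butyl dicarbonate, CC(C)(C)OC(=O)OC(=O)OC(C)(C)C
Why: DMAP-catalysed O-acylation with Boc2O converts both salicylaldehyde-type phenols into aryl tert-butyl carbonates, the usual way to set up ortho-quinone methide precursors, and nothing else in 9 is nucleophilic.

**Step 9**
Reactants: 10 7,4'-bis-O-Boc-8,3'-diformyl-3,5-bis-O-MOM-kaempferol
Product: 11 7,4'-bis-O-Boc-8,3'-bis(hydroxymethyl)-3,5-bis-O-MOM-kaempferol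
Conditions: BH3·THF (1.5 equiv), THF, −20 → 0 °C; pH 7 phosphate buffer
Reagents that add atoms: none
Why: Borane reduction of the two aryl aldehydes runs through neutral alkoxyboranes, so no free alkoxide is formed that could trigger carbonate migration, and the aldehydes should react far faster than the electron-rich γ-pyrone carbonyl.

**Step 10**
Reactants: 11 7,4'-bis-O-Boc-8,3'-bis(hydroxymethyl)-3,5-bis-O-MOM-kaempferol; 12 2-methylprop-1-enylmagnesium bromide
Product: 15 3,5-bis-O-MOM-broussoflavonol F, via bis(benzylic tert-butyl carbonate) diphenol 13 (not isolated), via bis(ortho-quinone methide) 14 (not isolated)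
Conditions: 12 (6 equiv), CuBr·SMe2 (0.2 equiv), THF, −78 → 0 °C; aq. NH4Cl
Reagents that add atoms: none
Why: Each magnesium alkoxide formed from a benzylic alcohol attacks the neighbouring aryl carbonate through a six-membered transition state and passes the tert-butoxycarbonyl group to the benzylic oxygen (13), after which the magnesium phenoxide expels tert-butyl carbonate to give the ortho-quinone methide (14). The isobutenyl nucleophile then adds to the exocyclic methylene in a 1,4-sense, the ring regains aromaticity, and the CH2–CH bond of a prenyl group results at C8 and at C3'. The closest known reaction type is the base-triggered generation of ortho-quinone methides from O-Boc salicyl alcohols with in situ conjugate addition of Grignard reagents, here run twice in one molecule. No ring is closed and no stereocentre is created; the trisubstituted alkene is delivered intact, so the chain cannot transpose to a 1,1-dimethylallyl group. The step needs chemoselectivity for the quinone methides over the C4 carbonyl and C2 of the chromone: the γ-pyrone carbonyl is a vinylogous ester flanked by the 3- and 5-OMOM groups, C2 is fully substituted, and the copper-modified reagent at low temperature should react first with the far more electrophilic, aromatization-driven quinone methides. The positions of attack are fixed by where the hydroxymethyl groups sit, so no C6/C8 or 3'/5' question arises here.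

**Step 11**
Reactants: 15 3,5-bis-O-MOM-broussoflavonol F
Product: 16 broussoflavonol F
Conditions: HCl (3 M aq.)/MeOH, 40 °C
Reagents that add atoms: none
Why: Acid-catalysed acetal cleavage (transacetalization to dimethoxymethane) removes both MOM groups, which are activated by the neighbouring C4 carbonyl, under conditions mild enough that the prenyl groups should not cyclize onto the adjacent phenols.

**Compound list**
1 | 2,4,6-trihydroxyacetophenone (phloroacetophenone) | CC(=O)c1c(O)cc(O)cc1O | starting material
2 | 1-[4-(benzyloxy)-2,6-dihydroxyphenyl]ethanone | CC(=O)c1c(O)cc(OCc2ccccc2)cc1O | intermediate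
3 | 1-[4-(benzyloxy)-2-hydroxy-6-(methoxymethoxy)phenyl]ethanone | CC(=O)c1c(O)cc(OCc2ccccc2)cc1OCOC | intermediate
4 | 4-(benzyloxy)benzaldehyde | O=Cc1ccc(OCc2ccccc2)cc1 | starting material
5 | (E)-1-[4-(benzyloxy)-2-hydroxy-6-(methoxymethoxy)phenyl]-3-[4-(benzyloxy)phenyl]prop-2-en-1-one | O=C(/C=C/c1ccc(OCc2ccccc2)cc1)c1c(O)cc(OCc2ccccc2)cc1OCOC | intermediate
6 | 7-(benzyloxy)-2-[4-(benzyloxy)phenyl]-3-hydroxy-5-(methoxymethoxy)-4H-chromen-4-one | O=c1c(O)c(-c2ccc(OCc3ccccc3)cc2)oc2cc(OCc3ccccc3)cc(OCOC)c12 | intermediate
7 | 7-(benzyloxy)-2-[4-(benzyloxy)phenyl]-3,5-bis(methoxymethoxy)-4H-chromen-4-one | O=c1c(OCOC)c(-c2ccc(OCc3ccccc3)cc2)oc2cc(OCc3ccccc3)cc(OCOC)c12 | intermediate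
8 | 3,5-bis-O-MOM-kaempferol [7-hydroxy-2-(4-hydroxyphenyl)-3,5-bis(methoxymethoxy)-4H-chromen-4-one] | O=c1c(OCOC)c(-c2ccc(O)cc2)oc2cc(O)cc(OCOC)c12 | intermediate
9 | 8,3'-diformyl-3,5-bis-O-MOM-kaempferol [2-(3-formyl-4-hydroxyphenyl)-7-hydroxy-3,5-bis(methoxymethoxy)-4-oxo-4H-chromene-8-carbaldehyde] | O=Cc1cc(-c2oc3c(C=O)c(O)cc(OCOC)c3c(=O)c2OCOC)ccc1O | intermediate
10 | 7,4'-bis-O-Boc-8,3'-diformyl-3,5-bis-O-MOM-kaempferol | O=Cc1cc(-c2oc3c(C=O)c(OC(=O)OC(C)(C)C)cc(OCOC)c3c(=O)c2OCOC)ccc1OC(=O)OC(C)(C)C | intermediate
11 | 7,4'-bis-O-Boc-8,3'-bis(hydroxymethyl)-3,5-bis-O-MOM-kaempferol | OCc1cc(-c2oc3c(CO)c(OC(=O)OC(C)(C)C)cc(OCOC)c3c(=O)c2OCOC)ccc1OC(=O)OC(C)(C)C | intermediate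
12 | 2-methylprop-1-enylmagnesium bromide (THF solution) | CC(C)=C[Mg]Br | starting material
13 | 8,3'-bis[(tert-butoxycarbonyloxy)methyl]-3,5-bis-O-MOM-kaempferol, drawn in neutral form; present as its bis(magnesium phenoxide) in the flask of step 10 | CC(C)(C)OC(=O)OCc1cc(-c2oc3c(COC(=O)OC(C)(C)C)c(O)cc(OCOC)c3c(=O)c2OCOC)ccc1O | intermediate
14 | bis(ortho-quinone methide), 3,5-bis(methoxymethoxy)-8-methylidene-2-(3-methylidene-4-oxocyclohexa-1,5-dien-1-yl)-4H-chromene-4,7(8H)-dione; formed in the flask of step 10 | C=C1C=C(C2=C(OCOC)C(=O)C3=C(O2)C(=C)C(=O)C=C3OCOC)C=CC1=O | intermediate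
15 | 3,5-bis-O-MOM-broussoflavonol F | CC(C)=CCc1cc(-c2oc3c(CC=C(C)C)c(O)cc(OCOC)c3c(=O)c2OCOC)ccc1O | intermediate
16 | broussoflavonol F | CC(C)=CCc1cc(-c2oc3c(CC=C(C)C)c(O)cc(O)c3c(=O)c2O)ccc1O | target

**Summary**
Total step count: 11. Longest linear sequence: 11 steps (1 → 16).

**Steps most likely to fail**

Step 10. The Grignard reagent may add to the C4 carbonyl or to a carbonate carbonyl, the cascade may stall after only one of the two eliminations, or a quinone methide may self-condense before it is captured. The fallback sets out from 11 and returns at 15, replacing quinone methide capture by cross-coupling. Appel bromination (CBr4, PPh3, CH2Cl2, 0 °C) should give the bis(bromomethyl) bis(carbonate) F1. A twofold Stille coupling with tributyl(2-methylprop-1-enyl)stannane and Pd(PPh3)4 (zerovalent palladium) in THF at 65 °C, under neutral conditions that spare the carbonates, should give the doubly prenylated bis(carbonate) F2. Methanolysis of the two aryl carbonates (K2CO3, MeOH, rt) then leads to 15.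

Step 7. Formylation may go to C6 instead of C8 on ring A, may stay incomplete on the less activated ring-B phenol, or the 5-MOM group may be lost through magnesium chelation. The fallback sets out from 8 and returns at 9, delivering the carbon from the phenol oxygen by a sigmatropic shift. Allylation (allyl bromide, K2CO3, acetone, reflux) should give the bis(allyl ether) F3. A twofold aromatic Claisen rearrangement (N,N-diethylaniline, about 190 °C) is expected to go to C8 and C3' and give the 8,3'-diallyl diphenol F4. Alkene isomerization into conjugation (RuHCl(CO)(PPh3)3, toluene, 80 °C) should give the 8,3'-bis[(E)-prop-1-enyl] diphenol F5. Lemieux–Johnson cleavage (OsO4 cat., NaIO4, 2,6-lutidine, dioxane/water) of the two propenyl groups then gives 9; the tetrasubstituted C2=C3 bond should be too hindered and electron-poor to compete.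

Step 4. After epoxidation the phenoxide may open the epoxide at the α-carbon in a 5-exo mode and divert the chalcone to an aurone, a known tendency of chalcones with a 6'-oxygen substituent. The fallback sets out from 5 and returns at 6, separating ring closure from hydroxylation. Oxa-Michael cyclization (NaOAc, EtOH, reflux) should give the racemic flavanone F6. Dehydrogenation (I2, pyridine, 90 °C) should give the flavone F7. Epoxidation of its C2=C3 bond with dimethyldioxirane (acetone/CH2Cl2, 0 °C), followed by acid-catalysed opening of the epoxide (TsOH cat.), then gives flavonol 6.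

**Further compounds**
F1 | step 10 | 7,4'-bis-O-Boc-8,3'-bis(bromomethyl)-3,5-bis-O-MOM-kaempferol | BrCc1cc(-c2oc3c(CBr)c(OC(=O)OC(C)(C)C)cc(OCOC)c3c(=O)c2OCOC)ccc1OC(=O)OC(C)(C)C
F2 | step 10 | 7,4'-bis-O-Boc-3,5-bis-O-MOM-broussoflavonol F | CC(C)=CCc1cc(-c2oc3c(CC=C(C)C)c(OC(=O)OC(C)(C)C)cc(OCOC)c3c(=O)c2OCOC)ccc1OC(=O)OC(C)(C)C
F3 | step 7 | 7,4'-bis-O-allyl-3,5-bis-O-MOM-kaempferol | C=CCOc1ccc(-c2oc3cc(OCC=C)cc(OCOC)c3c(=O)c2OCOC)cc1
F4 | step 7 | 8,3'-diallyl-3,5-bis-O-MOM-kaempferol | C=CCc1cc(-c2oc3c(CC=C)c(O)cc(OCOC)c3c(=O)c2OCOC)ccc1O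
F5 | step 7 | 8,3'-bis[(E)-prop-1-enyl]-3,5-bis-O-MOM-kaempferol | C/C=C/c1cc(-c2oc3c(/C=C/C)c(O)cc(OCOC)c3c(=O)c2OCOC)ccc1O
F6 | step 4 | 7-(benzyloxy)-2-[4-(benzyloxy)phenyl]-5-(methoxymethoxy)chroman-4-one (racemic) | O=C1CC(c2ccc(OCc3ccccc3)cc2)Oc2cc(OCc3ccccc3)cc(OCOC)c12
F7 | step 4 | 7-(benzyloxy)-2-[4-(benzyloxy)phenyl]-5-(methoxymethoxy)-4H-chromen-4-one | O=c1cc(-c2ccc(OCc3ccccc3)cc2)oc2cc(OCc3ccccc3)cc(OCOC)c12
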